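**Plan**

- Retrosynthesis: the lactone C–O bond is cut first (keto acid). The aryl–CH bond is cut next, together with the seven-membered ring, back to a cyclopropanol fused to a cyclohexene. Then the cyclopropane CH2 and the carboxyl carbon are removed (achiral 4,4-disubstituted cyclohexadienone). Last, the bond between the two quaternary carbons is cut (tertiary benzylic chloride + 3-ethoxycyclohexenone).
- Forward: the dibromo(ethyl)arene is fixed in step 1. The sequence is cyclohexenone, cyclohexadienone, vinyl adduct, acid, 1-hydroxybicyclo[4.1.0]heptene. One step then turns the six-membered ring into the cycloheptenone and closes the tetralin ring. The γ-lactone closes last.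
- Enabling feature: in the seven-membered ring the benzylic CH is β to the ring ketone (through the CH–O carbon) and 1,3 to the quaternary C–CH3 that carries the CMe2–aryl group. A radical at that carbon is therefore the ring-expansion product of a cyclopropanol, and it sits one six-membered transition state away from an ortho carbon of the aryl ring. The 3,5-dibromo-4-ethylphenyl ring has two equivalent ortho carbons.
- Stereochemistry: the absolute configuration comes from a [Rh(cod)2]BF4/(S)-BINAP desymmetrisation of the dienone, which sets the quaternary C–CH3 and the CH–CO2H together. The benzylic CH is set by the tether in the key step, and the CH–O by intramolecular delivery from the carboxyl group in the last step.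

Key step: step 13

Remark on the chemistry: the intermediates that carry only the quaternary C–CH3 centre before the dienone are racemic; this is of no consequence because that centre becomes prochiral in the dienone.

**Route**

Step 1
Reactants: 1 methyl 4-ethylbenzoate
Product: 2 methyl 3,5-dibromo-4-ethylbenzoate
Conditions: 1,3-dibromo-5,5-dimethylhydantoin (1.1 equiv), conc. H2SO4, 0 °C to rt, dark
Reagents that add atoms: 1,3-dibromo-5,5-dimethylhydantoin, CC1(C)N(Br)C(=O)N(Br)C1=O
Why: Electrophilic aromatic bromination in sulfuric acid, in which the ethyl group (ortho) and the protonated ester (meta) direct both bromines to the two positions flanking the ethyl group, so the halogen pattern of the target is fixed before any sensitive group exists.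

Step 2
Reactants: 2 methyl 3,5-dibromo-4-ethylbenzoate
Product: 3 2-(3,5-dibromo-4-ethylphenyl)propan-2-ol
Conditions: MeMgBr (3 equiv), THF, 0 °C to rt; aq. NH4Cl
Reagents that add atoms: methylmagnesium bromide, C[Mg]Br
Why: Double Grignard addition to the ester should give the tertiary benzylic alcohol, the aryl bromides being inert to MeMgBr at this temperature.

Step 3
Reactants: 3 2-(3,5-dibromo-4-ethylphenyl)propan-2-ol
Product: 4 1,3-dibromo-5-(2-chloropropan-2-yl)-2-ethylbenzene
Conditions: HCl (gas), CaCl2, CH2Cl2, 0 °C; used crude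
Reagents that add atoms: hydrogen chloride, Cl
Why: SN1 substitution of a tertiary benzylic alcohol by chloride gives the cation precursor for step 5.

Step 4
Reactants: 5 3-ethoxycyclohex-2-en-1-one
Product: 6 1-ethoxy-3-(trimethylsilyloxy)cyclohexa-1,3-diene
Conditions: LiN(iPr)2, THF, −78 °C; Me3SiCl; non-aqueous work-up
Reagents that add atoms: chlorotrimethylsilane, C[Si](C)(C)Cl
Why: Kinetic α'-deprotonation of the vinylogous ester (Stork–Danheiser enolate) and O-silylation give the 1-alkoxy-3-siloxy diene, which is nucleophilic at its terminal carbon.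

Step 5
Reactants: 6 1-ethoxy-3-(trimethylsilyloxy)cyclohexa-1,3-diene; 4 1,3-dibromo-5-(2-chloropropan-2-yl)-2-ethylbenzene
Product: 7 6-[2-(3,5-dibromo-4-ethylphenyl)propan-2-yl]-3-ethoxycyclohex-2-en-1-one (racemic)
Conditions: TiCl4 (1.1 equiv), CH2Cl2, −78 to −40 °C; aq. NaHCO3
Reagents that add atoms: none
Why: Lewis-acid-mediated α-tert-alkylation of a silyl enol ether (Reetz alkylation, a vinylogous Mukaiyama-type SN1 reaction), in which TiCl4 ionises 4 to the tertiary benzylic cation and the terminal carbon of diene 6 takes it up, forming the benzylic quaternary carbon next to a CH.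

Step 6
Reactants: 7 6-[2-(3,5-dibromo-4-ethylphenyl)propan-2-yl]-3-ethoxycyclohex-2-en-1-one
Product: 8 6-[2-(3,5-dibromo-4-ethylphenyl)propan-2-yl]-3-ethoxy-6-methylcyclohex-2-en-1-one (racemic)
Conditions: LiN(iPr)2, THF, −78 °C; MeI, DMPU, −78 to 0 °C
Reagents that add atoms: iodomethane, CI
Why: Kinetic α'-deprotonation and SN2 methylation (second Stork–Danheiser alkylation) complete the two adjacent quaternary carbons, with only the small electrophile MeI asked to enter next to the tertiary alkyl group.

Step 7
Reactants: 8 6-[2-(3,5-dibromo-4-ethylphenyl)propan-2-yl]-3-ethoxy-6-methylcyclohex-2-en-1-one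
Product: 10 4-[2-(3,5-dibromo-4-ethylphenyl)propan-2-yl]-4-methylcyclohex-2-en-1-one (racemic), via allylic alcohol 9 (not isolated)
Conditions: LiAlH4, Et2O, 0 °C; then 1 M aq. HCl, THF, rt
Reagents that add atoms: water, O
Why: Stork–Danheiser transposition, in which 1,2-reduction of the vinylogous ester and acid hydrolysis of the allylic enol ether 9 give the 4,4-disubstituted cyclohexenone, the new carbonyl oxygen coming from water.

Step 8
Reactants: 10 4-[2-(3,5-dibromo-4-ethylphenyl)propan-2-yl]-4-methylcyclohex-2-en-1-one
Product: 12 4-[2-(3,5-dibromo-4-ethylphenyl)propan-2-yl]-4-methylcyclohexa-2,5-dien-1-one (achiral), via trimethylsilyl dienol ether 11 (not isolated)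
Conditions: LiN(iPr)2, THF, −78 °C; Me3SiCl; then Pd(OAc)2 (10 mol %), O2 (1 atm), DMSO, rt
Reagents that add atoms: chlorotrimethylsilane, C[Si](C)(C)Cl (carried only in intermediate 11)
Why: Ito–Saegusa dehydrogenation, in which only the α' protons can be removed (the γ carbon is quaternary) and Pd(OAc)2-catalysed dehydrosilylation of 11 under neutral conditions gives the cross-conjugated dienone without acid that could cleave its ipso-alkyl bond; the racemic centre becomes a prochiral carbon with two enantiotopic enone halves.

Step 9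
Reactants: 12 4-[2-(3,5-dibromo-4-ethylphenyl)propan-2-yl]-4-methylcyclohexa-2,5-dien-1-one
Product: 13 (4R,5S)-4-[2-(3,5-dibromo-4-ethylphenyl)propan-2-yl]-5-ethenyl-4-methylcyclohex-2-en-1-one
Conditions: [Rh(cod)2]BF4 (3 mol %), (S)-BINAP (3.3 mol %), potassium vinyltrifluoroborate (2 equiv), toluene/H2O, 100 °C
Reagents that add atoms: potassium vinyltrifluoroborate, [K+].C=C[B-](F)(F)F
Why: Asymmetric 1,4-addition of an alkenylboron reagent (Hayashi–Miyaura reaction) used as a desymmetrisation, in which the vinyl group enters anti to the bulky 2-arylpropan-2-yl group and the (S)-ligand, which delivers to the 2si face of cyclohex-2-enones, finds that anti face on only one of the two enantiotopic alkenes, so the quaternary carbon and the adjacent CH are set together.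

Step 10
Reactants: 13 (4R,5S)-4-[2-(3,5-dibromo-4-ethylphenyl)propan-2-yl]-5-ethenyl-4-methylcyclohex-2-en-1-one
Product: 15 (1R,2R)-2-[2-(3,5-dibromo-4-ethylphenyl)propan-2-yl]-2-methyl-5-oxocyclohex-3-ene-1-carboxylic acid, via aldehyde 14 (not isolated)
Conditions: O3, CH2Cl2/MeOH, −78 °C (Sudan Red 7B end point); Me2S; then NaClO2, NaH2PO4, 2-methylbut-2-ene, t-BuOH/H2O, rt
Reagents that add atoms: ozone, [O-][O+]=O; sodium chlorite, [Na+].[O-]Cl=O
Why: Ozonolysis of the electron-richer vinyl group in the presence of the enone, followed by Pinnick oxidation of aldehyde 14, should give the acid with the carboxyl already in its more stable position trans to the large group.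

Step 11
Reactants: 15 (1R,2R)-2-[2-(3,5-dibromo-4-ethylphenyl)propan-2-yl]-2-methyl-5-oxocyclohex-3-ene-1-carboxylic acid
Product: 16 trimethylsilyl (1R,6R)-6-[2-(3,5-dibromo-4-ethylphenyl)propan-2-yl]-6-methyl-3-(trimethylsilyloxy)cyclohexa-2,4-diene-1-carboxylate
Conditions: Me3SiOTf (2.4 equiv), Et3N (3 equiv), CH2Cl2, 0 °C; pentane extraction, used crude
Reagents that add atoms: trimethylsilyl trifluoromethanesulfonate, C[Si](C)(C)OS(=O)(=O)C(F)(F)F
Why: Soft enolisation, in which the enone has no γ hydrogen so only the α' CH2 can be enolised and the 2-siloxy-1,3-diene forms regiospecifically while the acid is masked as its silyl ester.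

Step 12
Reactants: 16 trimethylsilyl (1R,6R)-6-[2-(3,5-dibromo-4-ethylphenyl)propan-2-yl]-6-methyl-3-(trimethylsilyloxy)cyclohexa-2,4-diene-1-carboxylate
Product: 18 (1S,2R,3R,6S)-3-[2-(3,5-dibromo-4-ethylphenyl)propan-2-yl]-6-hydroxy-3-methylbicyclo[4.1.0]hept-4-ene-2-carboxylic acid, via bis-silylated cyclopropane 17 (not isolated)
Conditions: Et2Zn, CH2I2, CH2Cl2, 0 °C to rt; then K2CO3 (cat.), MeOH, 0 °C; pH 5 buffer; used without chromatography
Reagents that add atoms: diiodomethane, ICI
Why: Simmons–Smith cyclopropanation (Furukawa variant, EtZnCH2I) occurs at the electron-rich silyl enol ether double bond of the 2-siloxydiene, and methanolysis of both silyl groups of 17 gives the 1-vinylcyclopropanol acid; the CH2 is drawn on the face of the carboxyl group (anti to the large group), but this configuration is lost in step 13 and either diastereomer serves.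

Step 13
Reactants: 18 (1S,2R,3R,6S)-3-[2-(3,5-dibromo-4-ethylphenyl)propan-2-yl]-6-hydroxy-3-methylbicyclo[4.1.0]hept-4-ene-2-carboxylic acid
Product: 19 (5S,10R,12R)-2,4-dibromo-3-ethyl-10,11,11-trimethyl-7-oxo-6,7,10,11-tetrahydro-5H-5,10-methanobenzo[9]annulene-12-carboxylic acid (the target without its lactone C–O bond: CH2 in place of CH–O and a free CO2H)
Conditions: manganese tris(pyridine-2-carboxylate), Mn(C6H4NO2)3 (2.5 equiv), DMF, degassed, 0 °C to rt
Reagents that add atoms: none
Why: Proposed new method: ligand exchange puts the cyclopropanol oxygen of 18 on trivalent manganese, inner-sphere electron transfer gives the alkoxy radical, and β-scission of the ring-fusion bond of the bicyclo[4.1.0]heptene expands the six-membered ring to the cyclohept-2-enone with a secondary radical β to the new ketone; this radical attacks an ortho carbon of the aryl ring, and a second equivalent of oxidant takes the cyclohexadienyl radical to the cation, which loses a proton to restore the arene. The closest known reactions are the ring expansion–cyclisation of 1-siloxy- and 1-hydroxybicyclo[n.1.0]alkanes with iron trichloride, iron trinitrate or manganese tris(pyridine-2-carboxylate), in which the ring-expanded β-keto radical is caught by a tethered alkene, and the oxidative cyclisation of cyclopropanol-derived β-keto radicals onto arenes in cascades; new here is the capture of the ring-expanded radical by an arene to close a bridged ring. The six-membered carbocycle closes by ortho attack of the radical on the arene (Ar2-6, 6-exo with respect to the attacked aromatic C=C), whereas the seven-membered ring is not closed but arises by C–C cleavage of the fused cyclopropane. The new benzylic stereocentre is set by the tether, because the aryl group can reach the radical only on the ring face cis to the C–CMe2Ar bond of the quaternary centre fixed in step 9, and both cyclopropane diastereomers of 18 converge on the same planar radical. The step needs cleavage of the internal over the external cyclopropane bond (secured by the secondary versus primary radical), and it needs ortho attack to beat ipso attack, oxidation and hydrogen abstraction (favoured by the quaternary centres that hold the arene over the radical, by the match of a nucleophilic alkyl radical with the electron-poor dibromoarene, and by a mild oxidant free of chloride and divalent copper). No regiochemical choice arises on the arene, because its two ortho carbons are equivalent.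

Step 14
Reactants: 19 (5S,10R,12R)-2,4-dibromo-3-ethyl-10,11,11-trimethyl-7-oxo-6,7,10,11-tetrahydro-5H-5,10-methanobenzo[9]annulene-12-carboxylic acid
Product: 20 salimabromide
Conditions: PhI(OH)OTs (1.2 equiv), MeCN, 50 °C
Reagents that add atoms: none
Why: Hypervalent-iodine α-oxylactonisation of a keto acid (Koser's reagent), in which the enone can enolise only toward its α' CH2, the enol is captured by trivalent iodine, and the carboxylate, which can reach this carbon only from the face on which it sits, displaces iodobenzene (5-exo-tet), so the CH–O stereocentre is set by intramolecular delivery.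

**Compound list**

1 | methyl 4-ethylbenzoate | CCc1ccc(cc1)C(=O)OC | starting material
2 | methyl 3,5-dibromo-4-ethylbenzoate | CCc1c(Br)cc(cc1Br)C(=O)OC | intermediate
3 | 2-(3,5-dibromo-4-ethylphenyl)propan-2-ol | CCc1c(Br)cc(cc1Br)C(C)(C)O | intermediate
4 | 1,3-dibromo-5-(2-chloropropan-2-yl)-2-ethylbenzene | CCc1c(Br)cc(cc1Br)C(C)(C)Cl | intermediate
5 | 3-ethoxycyclohex-2-en-1-one | CCOC1=CC(=O)CCC1 | starting material
6 | 1-ethoxy-3-(trimethylsilyloxy)cyclohexa-1,3-diene | CCOC1=CC(O[Si](C)(C)C)=CCC1 | intermediate
7 | 6-[2-(3,5-dibromo-4-ethylphenyl)propan-2-yl]-3-ethoxycyclohex-2-en-1-one (racemic) | CCOC1=CC(=O)C(CC1)C(C)(C)c1cc(Br)c(CC)c(Br)c1 | intermediate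
8 | 6-[2-(3,5-dibromo-4-ethylphenyl)propan-2-yl]-3-ethoxy-6-methylcyclohex-2-en-1-one (racemic) | CCOC1=CC(=O)C(C)(CC1)C(C)(C)c1cc(Br)c(CC)c(Br)c1 | intermediate
9 | 6-[2-(3,5-dibromo-4-ethylphenyl)propan-2-yl]-3-ethoxy-6-methylcyclohex-2-en-1-ol (racemic, not isolated) | CCOC1=CC(O)C(C)(CC1)C(C)(C)c1cc(Br)c(CC)c(Br)c1 | intermediate
10 | 4-[2-(3,5-dibromo-4-ethylphenyl)propan-2-yl]-4-methylcyclohex-2-en-1-one (racemic) | CC1(CCC(=O)C=C1)C(C)(C)c1cc(Br)c(CC)c(Br)c1 | intermediate
11 | {4-[2-(3,5-dibromo-4-ethylphenyl)propan-2-yl]-4-methylcyclohexa-1,5-dien-1-yl}oxy(trimethyl)silane (not isolated) | CC1(CC=C(O[Si](C)(C)C)C=C1)C(C)(C)c1cc(Br)c(CC)c(Br)c1 | intermediate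
12 | 4-[2-(3,5-dibromo-4-ethylphenyl)propan-2-yl]-4-methylcyclohexa-2,5-dien-1-one | CC1(C=CC(=O)C=C1)C(C)(C)c1cc(Br)c(CC)c(Br)c1 | intermediate
13 | (4R,5S)-4-[2-(3,5-dibromo-4-ethylphenyl)propan-2-yl]-5-ethenyl-4-methylcyclohex-2-en-1-one | C=C[C@@H]1CC(=O)C=C[C@@]1(C)C(C)(C)c1cc(Br)c(CC)c(Br)c1 | intermediate
14 | (1R,2R)-2-[2-(3,5-dibromo-4-ethylphenyl)propan-2-yl]-2-methyl-5-oxocyclohex-3-ene-1-carbaldehyde (not isolated) | O=C[C@@H]1CC(=O)C=C[C@@]1(C)C(C)(C)c1cc(Br)c(CC)c(Br)c1 | intermediate
15 | (1R,2R)-2-[2-(3,5-dibromo-4-ethylphenyl)propan-2-yl]-2-methyl-5-oxocyclohex-3-ene-1-carboxylic acid | OC(=O)[C@@H]1CC(=O)C=C[C@@]1(C)C(C)(C)c1cc(Br)c(CC)c(Br)c1 | intermediate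
16 | trimethylsilyl (1R,6R)-6-[2-(3,5-dibromo-4-ethylphenyl)propan-2-yl]-6-methyl-3-(trimethylsilyloxy)cyclohexa-2,4-diene-1-carboxylate | C[Si](C)(C)OC(=O)[C@@H]1C=C(O[Si](C)(C)C)C=C[C@@]1(C)C(C)(C)c1cc(Br)c(CC)c(Br)c1 | intermediate
17 | trimethylsilyl (1S,2R,3R,6S)-3-[2-(3,5-dibromo-4-ethylphenyl)propan-2-yl]-3-methyl-6-(trimethylsilyloxy)bicyclo[4.1.0]hept-4-ene-2-carboxylate (not isolated) | C[Si](C)(C)OC(=O)[C@@H]1[C@@H]2C[C@]2(O[Si](C)(C)C)C=C[C@@]1(C)C(C)(C)c1cc(Br)c(CC)c(Br)c1 | intermediate
18 | (1S,2R,3R,6S)-3-[2-(3,5-dibromo-4-ethylphenyl)propan-2-yl]-6-hydroxy-3-methylbicyclo[4.1.0]hept-4-ene-2-carboxylic acid | OC(=O)[C@@H]1[C@@H]2C[C@]2(O)C=C[C@@]1(C)C(C)(C)c1cc(Br)c(CC)c(Br)c1 | intermediate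
19 | (5S,10R,12R)-2,4-dibromo-3-ethyl-10,11,11-trimethyl-7-oxo-6,7,10,11-tetrahydro-5H-5,10-methanobenzo[9]annulene-12-carboxylic acid | CCc1c(Br)cc2c(c1Br)[C@H]1CC(=O)C=C[C@](C)([C@@H]1C(=O)O)C2(C)C | intermediate
20 | salimabromide | CCc1c(Br)cc2c(c1Br)[C@H]1[C@@H]3OC(=O)[C@H]1[C@@](C)(C=CC3=O)C2(C)C | target

**Summary**

Total step count: 14. Longest linear sequence: 13 steps (from 1 through steps 1–3 and 5–14).

**Steps most likely to fail**

Step 13 (proposed new method). The ring-expanded radical may be oxidised to the alkene, reduced by the solvent, or attack the ipso carbon before it closes onto the ortho carbon. The fallback sets out from 18 and comes back at 19, replacing the radical closure by a polar one of known types. FeCl3 in DMF at 0 °C should give, by the known ring expansion with chlorine transfer, 7-chloro-2-[2-(3,5-dibromo-4-ethylphenyl)propan-2-yl]-2-methyl-5-oxocyclohept-3-ene-1-carboxylic acid F1. NaOAc in refluxing MeOH should then eliminate HCl to the cross-conjugated (1R,2R)-2-[2-(3,5-dibromo-4-ethylphenyl)propan-2-yl]-2-methyl-5-oxocyclohepta-3,6-diene-1-carboxylic acid F2. CF3SO3H in CH2Cl2 at 0 °C should effect the intramolecular Friedel–Crafts conjugate addition of the arene to the unhindered β-carbon of the dienone (6-exo), giving 19. The attacked aromatic carbon is ortho and para to the two bromines and ortho to the tertiary alkyl group, and the other β-carbon is neopentyl; the benzylic configuration is again set by the tether.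

Step 9. Insertion at the β-carbon next to the quaternary centre may be slow, or the two enantiotopic alkenes may be poorly distinguished. The fallback sets out from 12 and comes back at 15, replacing catalytic desymmetrisation by substrate-controlled addition and classical resolution. Vinylmagnesium bromide with CuBr·SMe2 (cat.) in THF at −40 °C should add anti to the large group and give racemic (4R*,5S*)-4-[2-(3,5-dibromo-4-ethylphenyl)propan-2-yl]-5-ethenyl-4-methylcyclohex-2-en-1-one F3. The conditions of step 10 should take it through the racemic aldehyde F4 to the racemic acid F5. Crystallisation with 1-phenylethylamine (enantiomer chosen so that the required salt is the less soluble one) should give the salt of the (1R,2R)-acid F6, and acidification returns 15.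

Step 14. Enolisation toward the CH2 next to the bridgehead may be slow, or the iodine-bound intermediate may be captured on the face the carboxylate cannot reach. The fallback sets out from 19 and comes back at 20, replacing the one-step oxidative coupling by halogenation and substitution. PhNMe3Br3 in THF at 0 °C should brominate the α' position to give the α'-bromo keto acid F7 (both epimers at CHBr). K2CO3 with Bu4NBr (cat.) in DMF at rt should close the lactone by SN2 attack of the carboxylate (5-exo-tet) on the epimer with bromine anti to it, the other epimer being fed in by bromide exchange.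

**Further compounds**

F1 | step 13 | 7-chloro-2-[2-(3,5-dibromo-4-ethylphenyl)propan-2-yl]-2-methyl-5-oxocyclohept-3-ene-1-carboxylic acid (C-1 and C-2 as in 18, both C-7 epimers) | OC(=O)[C@@H]1C(Cl)CC(=O)C=C[C@@]1(C)C(C)(C)c1cc(Br)c(CC)c(Br)c1
F2 | step 13 | (1R,2R)-2-[2-(3,5-dibromo-4-ethylphenyl)propan-2-yl]-2-methyl-5-oxocyclohepta-3,6-diene-1-carboxylic acid | OC(=O)[C@@H]1C=CC(=O)C=C[C@@]1(C)C(C)(C)c1cc(Br)c(CC)c(Br)c1
F3 | step 9 | racemic (4R*,5S*)-4-[2-(3,5-dibromo-4-ethylphenyl)propan-2-yl]-5-ethenyl-4-methylcyclohex-2-en-1-one | C=C[C@@H]1CC(=O)C=C[C@@]1(C)C(C)(C)c1cc(Br)c(CC)c(Br)c1.C=C[C@H]1CC(=O)C=C[C@]1(C)C(C)(C)c1cc(Br)c(CC)c(Br)c1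
F4 | step 9 | racemic (1R*,2R*)-2-[2-(3,5-dibromo-4-ethylphenyl)propan-2-yl]-2-methyl-5-oxocyclohex-3-ene-1-carbaldehyde (not isolated) | O=C[C@@H]1CC(=O)C=C[C@@]1(C)C(C)(C)c1cc(Br)c(CC)c(Br)c1.O=C[C@H]1CC(=O)C=C[C@]1(C)C(C)(C)c1cc(Br)c(CC)c(Br)c1
F5 | step 9 | racemic (1R*,2R*)-2-[2-(3,5-dibromo-4-ethylphenyl)propan-2-yl]-2-methyl-5-oxocyclohex-3-ene-1-carboxylic acid | OC(=O)[C@@H]1CC(=O)C=C[C@@]1(C)C(C)(C)c1cc(Br)c(CC)c(Br)c1.OC(=O)[C@H]1CC(=O)C=C[C@]1(C)C(C)(C)c1cc(Br)c(CC)c(Br)c1
F6 | step 9 | 1-phenylethan-1-aminium (1R,2R)-2-[2-(3,5-dibromo-4-ethylphenyl)propan-2-yl]-2-methyl-5-oxocyclohex-3-ene-1-carboxylate (the structure does not show the hand of the amine) | [O-]C(=O)[C@@H]1CC(=O)C=C[C@@]1(C)C(C)(C)c1cc(Br)c(CC)c(Br)c1.CC([NH3+])c1ccccc1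
F7 | step 14 | 19 carrying bromine on the CH2 between the ketone and the benzylic CH (2,4,6-tribromo acid, both epimers at CHBr) | CCc1c(Br)cc2c(c1Br)[C@H]1C(Br)C(=O)C=C[C@](C)([C@@H]1C(=O)O)C2(C)C
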